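Conversion of starting material into target leaves the sum of the two unchanged, so a fall in that sum in these closed runs reads as material going elsewhere, and that sum answers your request for a quick number.

| flask | starting material | gas phase | protic impurity | catalyst | remark | time |
|---|---|---|---|---|---|---|
| spring | 0.27 M | 78 mM (held) | 0.080 M | 4.4 mol% | run made earlier |  |
| summer | 0.60 M | 78 mM (held) | 0.080 M | 4.4 mol% | run made earlier |  |
| flask | 0.40 M | 78 mM (held) | 0.0800 M | 4.4 mol% |  | 2.0 min |

- spring (time / min: target / %, starting material / %): 0.200: 29, 74; 0.667: 60, 33; 1.00: 71, 17; 1.50: 70, 9; 2.50: 57, 0
- summer (time / min: target / %, starting material / %): 0.500: 72, 26; 1.00: 83, 3; 1.33: 72, 0; 2.00: 64, 0; 2.50: 55, 1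

(standard deviation of a reading: 1.5 percentage points)

- at the start none of the gas phase is in solution

1. the target standing at 2.0 min, as a percentage of the starting material charged
2. the change that raises the amount of target at 2.0 min, in percent of the starting material charged most ("none" if none brings more than 2 percentage points) (alpha / gamma / zeta / none)
3. amount of target at 2.0 min, in percent of the starting material charged, after gamma

- alpha: doubling the amount of catalyst, all else as stated
- gamma: doubling the saturation concentration of gas phase, all else as stated
- zeta: doubling the transfer coefficient of the gas phase, all else as stated

In the summer run the sum reads 86.0% at 1.00 min and 56.0% at 2.50 min. The fall of its natural logarithm per minute is the loss constant, 0.286 min⁻¹, a pseudo-first-order constant read from two readings and carrying their scatter. The spring run, charged at 0.27 M instead of 0.60 M, reads 0.290 min⁻¹ over the same interval, about the same, so the constant can be carried to the flask at 0.40 M.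

Integrating a first-order loss with that constant held gives the sum at a later time as the earlier sum times exp(−constant × elapsed time). The two runs average 87.0% at 1.00 min, so my own reckoning for the flask at 2.0 min is 65.4%, which counts any remaining starting material as target.

The forecast is slightly lower, at 64%. It names none as the best change and gives 61% after gamma, holding that “Speeding the main step only forms target earlier, so it decays longer”.

The flask gives 63.0%, the best change is none, and gamma leaves 34.7% against the forecast's 61%.

    gas phase ⇌ dissolved gas, rate k1*(csat - [dissolved gas]) (kL = 0.700 s⁻¹)
    starting material + dissolved gas + catalyst → catalyst + target (k = 36.0 L² mol⁻² s⁻¹)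
    dissolved gas + target → over-reaction product (k = 0.0670 L mol⁻¹ s⁻¹)
    dissolved gas + protic impurity → quenched reagent (k = 0.0550 L mol⁻¹ s⁻¹)

Net turnover to over-reaction product reaches 36.5% of the starting material charged by the asked time. The flask's own sum goes from 84.9% at 1.00 min to 63.5% at 2.00 min, a constant of 0.290 min⁻¹ beside the carried 0.286 min⁻¹. Carried on from 2.0 min, 0.286 min⁻¹ gives 11.4% for the neighbour read at 8.0 min, which holds 9.93% target.

Readings and results were generated by integration for substances that don't exist; noise was put on by code.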